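**Plan**
- Retrosynthesis: strip the C6 methyl, the C5=C6 unsaturation and the two acyl groups, then undo the syn hydration of C3a=C4. Cut C3a–C8a and C4–C5 together to reach an acyclic enyne bearing a 1-siloxy-vinylcyclopropane. Cut that chain at C3–C≡ (acetylide addition), C1–C2 (aldol) and C8=C8a (Wittig).
- Enabling feature: in the seven-membered ring the C7 carbonyl is the central atom of the five-carbon arc C5–C6–C7–C8–C8a, which ends at the quaternary C8a. That arc is a 1-oxygenated vinylcyclopropane in disguise, and the two-carbon unit C3a–C4 is an alkyne held to C8a by the three-atom tether C1–C2–C3.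
- Forward: a linear chain is assembled, then the five- and seven-membered rings arise together in step 7; the remaining steps adjust the periphery.
- Stereochemistry: C1 from a reagent-controlled boron aldol; C3 by chelation control from C1; C8a in the cycloaddition under control of C1 and C3; C3a and C4 by hydroboration anti to the angular methyl.

Key step: step 7

Remarks on the chemistry: locants follow the hydroazulene skeleton (C1 acetoxy, C3 carbinol, C3a, C4 aroyloxy, C6 methyl, C7 carbonyl, C8a angular methyl). The (−)-Ipc2BCl enolate of a methyl ketone is assumed to add to the re face of an aldehyde; the (+)-reagent is therefore used to obtain the (S)-carbinol.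

**Step 1**
Reactants: 1 methyl 1-hydroxycyclopropane-1-carboxylate; 2 tert-butyldimethylsilyl chloride
Product: 3 methyl 1-[(tert-butyldimethylsilyl)oxy]cyclopropane-1-carboxylate
Conditions: TBSCl, imidazole, DMF, rt
Reagents that add atoms: tert-butyldimethylsilyl chloride, CC(C)(C)[Si](C)(C)Cl
Why: Imidazole-promoted silylation masks the cyclopropanol oxygen, which becomes the C7 oxygen and the donor that activates the cyclopropane later.

**Step 2**
Reactants: 3 methyl 1-[(tert-butyldimethylsilyl)oxy]cyclopropane-1-carboxylate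
Product: 4 1-[(tert-butyldimethylsilyl)oxy]cyclopropane-1-carbaldehyde
Conditions: iBu2AlH (1.05 equiv), CH2Cl2, −78 °C; aqueous Rochelle salt
Reagents that add atoms: none
Why: Partial reduction of an α-silyloxy ester stops at the aldehyde because the tetrahedral aluminium hemiacetal persists at low temperature until work-up.

**Step 3**
Reactants: 4 1-[(tert-butyldimethylsilyl)oxy]cyclopropane-1-carbaldehyde; 5 2-(triphenylphosphoranylidene)propanal
Product: 6 (2E)-3-{1-[(tert-butyldimethylsilyl)oxy]cyclopropyl}-2-methylprop-2-enal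
Conditions: toluene, 100 °C
Reagents that add atoms: 2-(triphenylphosphoranylidene)propanal, CC(C=O)=P(c1ccccc1)(c1ccccc1)c1ccccc1
Why: Wittig olefination with a formyl-stabilised ylide gives the (E)-trisubstituted enal and places the future C8a methyl on the alkene.

**Step 4**
Reactants: 6 the (E)-enal; 7 3-methylbutan-2-one; 8 (+)-B-chlorodiisopinocampheylborane
Product: 11 (5S,6E)-7-{1-[(tert-butyldimethylsilyl)oxy]cyclopropyl}-5-hydroxy-2,6-dimethylhept-6-en-3-one, via enol borinate 9 (not isolated), via boron aldolate 10 (not isolated)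
Conditions: 7, (+)-Ipc2BCl, Et3N, Et2O, 0 °C; then 6, −78 to −20 °C; then H2O2, MeOH, pH 7 buffer, 0 °C
Reagents that add atoms: 3-methylbutan-2-one, CC(=O)C(C)C
Why: Diisopinocampheylboron-mediated aldol of a methyl ketone: the enolate formed on the methyl side adds through a cyclic transition state to the si face of the α-branched enal, setting the carbinol (the future C1) as S under reagent control.

**Step 5**
Reactants: 11 the β-hydroxy ketone; 12 ethynylmagnesium bromide
Product: 14 (3R,5S,6E)-7-{1-[(tert-butyldimethylsilyl)oxy]cyclopropyl}-6-methyl-3-(propan-2-yl)hept-6-en-1-yne-3,5-diol, via magnesium alkoxide 13 (not isolated)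
Conditions: HC≡CMgBr (4 equiv), THF–CH2Cl2, −78 to −20 °C; aqueous NH4Cl
Reagents that add atoms: ethynylmagnesium bromide, C#C[Mg]Br
Why: Chelation-controlled Grignard addition: the bromomagnesium alkoxide binds the ketone in a half-chair with the alkenyl group equatorial, and the slim acetylide attacks axially to give the tertiary carbinol with the 3R configuration.

**Step 6**
Reactants: 14 the diol; 15 acetic anhydride
Product: 16 (1E,3S,5R)-1-{1-[(tert-butyldimethylsilyl)oxy]cyclopropyl}-5-hydroxy-2-methyl-5-(propan-2-yl)hept-1-en-6-yn-3-yl acetate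
Conditions: Ac2O (1.2 equiv), pyridine, DMAP (cat.), CH2Cl2, 0 °C
Reagents that add atoms: acetic anhydride, CC(=O)OC(C)=O
Why: DMAP-catalysed acylation distinguishes the secondary allylic alcohol from the hindered tertiary propargylic one and installs the C1 acetate of the target at the outset.

**Step 7**
Reactants: 16 the enyne–siloxyvinylcyclopropane
Product: 17 (1S,3R,8aS)-7-[(tert-butyldimethylsilyl)oxy]-3-hydroxy-8a-methyl-3-(propan-2-yl)-1,2,3,5,6,8a-hexahydroazulen-1-yl acetate
Conditions: [Rh(CO)2Cl]2 (5 mol %), 1,2-dichloroethane (0.02 M), 70 °C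
Reagents that add atoms: none
Why: Monovalent rhodium inserts into the C7–C5 bond of the cyclopropane, activated by the siloxy donor on C7, to give a σ-alkyl/π-allyl rhodacycle spanning C5–C6–C7–C8–C8a; the tethered alkyne then inserts at the allyl terminus C8a, and reductive elimination joins C4 to C5, so C3a–C8a and C4–C5 form in one catalytic cycle. The closest known reaction is the rhodium-catalysed intramolecular [5+2] cycloaddition of alkynes with heteroatom-substituted vinylcyclopropanes. The five-membered ring closes in the alkyne-insertion event across the C1–C2–C3 tether, and the seven-membered ring closes by reductive elimination from the eight-membered rhodacycle. The only new stereocentre is the quaternary C8a: the rhodacycle must lie on one face of the nascent cyclopentene, the small free C3 hydroxyl (able to coordinate rhodium) and the C1 hydrogen point towards the metal, and the isopropyl and acetoxy groups point away, which puts the C8a methyl cis to both (8aS). The step needs this facial selectivity and [5+2] over alkyne oligomerisation; the two cyclopropane CH2 groups are equivalent so cleavage regiochemistry is not an issue, the (E)-alkene holds the tether trans to the cyclopropane as the metallacycle requires, and high dilution suppresses intermolecular paths. The product carries C7 as a regiodefined silyl enol ether and C3a=C4 as the only other alkene, the handle for the later syn hydration.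

**Step 8**
Reactants: 17 the cycloadduct; 18 ethylene glycol
Product: 19 (1S,3R,8aS)-7,7-(ethylenedioxy)-3-hydroxy-8a-methyl-3-(propan-2-yl)-1,2,3,5,6,7,8,8a-octahydroazulen-1-yl acetate
Conditions: ethylene glycol (10 equiv), camphorsulfonic acid (5 mol %), CH2Cl2, 0 °C to rt; Et3N quench
Reagents that add atoms: ethylene glycol, OCCO
Why: C-protonation of the silyl enol ether and capture of the oxocarbenium ion by the diol (transketalisation) masks the C7 ketone for the borane step under conditions mild enough for the tertiary allylic alcohol.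

**Step 9**
Reactants: 19 the ketal; 20 borane–tetrahydrofuran; 21 sodium perborate tetrahydrate
Product: 23 (1S,3R,3aR,4R,8aS)-7,7-(ethylenedioxy)-3,4-dihydroxy-8a-methyl-3-(propan-2-yl)decahydroazulen-1-yl acetate, via alkylborane 22 (not isolated)
Conditions: BH3·THF (3 equiv), THF, 0 °C to rt; then NaBO3·4H2O, THF–H2O, rt
Reagents that add atoms: sodium perborate tetrahydrate, [Na+].[Na+].O[B-]1(O)OO[B-](O)(O)OO1
Why: Hydroboration–oxidation: syn addition of B–H to the trisubstituted C3a=C4 alkene from the face opposite the C8a methyl and C3 isopropyl puts boron on C4 and hydrogen on C3a, setting the trans ring fusion (3aR) and the C4 alcohol (4R) together, with retention in the perborate oxidation.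

**Step 10**
Reactants: 23 the C4 alcohol; 24 4-acetoxybenzoyl chloride
Product: 25 (1S,3R,3aR,4R,8aS)-1-acetoxy-7,7-(ethylenedioxy)-3-hydroxy-8a-methyl-3-(propan-2-yl)decahydroazulen-4-yl 4-acetoxybenzoate
Conditions: 4-acetoxybenzoyl chloride (1.5 equiv), Et3N, DMAP (0.2 equiv), CH2Cl2, 0 °C to rt
Reagents that add atoms: 4-acetoxybenzoyl chloride, CC(=O)Oc1ccc(cc1)C(Cl)=O
Why: DMAP-catalysed acylation esterifies the secondary C4 alcohol while the tertiary C3 hydroxyl stays free; the phenol is carried as its acetate to survive the oxidations that follow.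

**Step 11**
Reactants: 25 the ketal diester; 26 water
Product: 27 (1S,3R,3aR,4R,8aS)-1-acetoxy-3-hydroxy-8a-methyl-7-oxo-3-(propan-2-yl)decahydroazulen-4-yl 4-acetoxybenzoate
Conditions: pyridinium p-toluenesulfonate (0.3 equiv), acetone–H2O (9:1), 50 °C
Reagents that add atoms: water, O
Why: Mild acid-catalysed ketal hydrolysis frees the C7 ketone without touching the three esters or the now non-allylic tertiary alcohol.

**Step 12**
Reactants: 27 the ketone
Product: 28 (1S,3R,3aR,4R,8aS)-1-acetoxy-3-hydroxy-8a-methyl-7-oxo-3-(propan-2-yl)-1,2,3,3a,4,7,8,8a-octahydroazulen-4-yl 4-acetoxybenzoate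
Conditions: IBX (3 equiv), DMSO–fluorobenzene (1:2), 70 °C
Reagents that add atoms: none
Why: IBX dehydrogenation of the ketone through its enol can only desaturate the C5–C6 side because C8a is quaternary, so the enone regiochemistry is enforced by the structure.

**Step 13**
Reactants: 28 the enone; 29 iodine
Product: 30 (1S,3R,3aR,4S,8aS)-1-acetoxy-3-hydroxy-6-iodo-8a-methyl-7-oxo-3-(propan-2-yl)-1,2,3,3a,4,7,8,8a-octahydroazulen-4-yl 4-acetoxybenzoate (the 4S descriptor reflects only the priority change caused by iodine)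
Conditions: I2 (2 equiv), pyridine–CH2Cl2 (1:1), 0 °C to rt
Reagents that add atoms: iodine, II
Why: α-Iodination of the enone by conjugate addition of pyridine, iodination of the resulting enolate and elimination places iodine on C6.

**Step 14**
Reactants: 30 the iodoenone; 31 tetramethylstannane
Product: 32 (1S,3R,3aR,4R,8aS)-1-acetoxy-3-hydroxy-6,8a-dimethyl-7-oxo-3-(propan-2-yl)-1,2,3,3a,4,7,8,8a-octahydroazulen-4-yl 4-acetoxybenzoate
Conditions: SnMe4 (3 equiv), Pd2(dba)3 (5 mol %), AsPh3 (20 mol %), copper iodide CuI (10 mol %), N-methylpyrrolidone, 60 °C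
Reagents that add atoms: tetramethylstannane, C[Sn](C)(C)C
Why: Stille coupling (oxidative addition of zerovalent palladium to the C6–I bond, copper-assisted transmetalation from tin, reductive elimination) installs the C6 methyl without base, so all esters survive.

**Step 15**
Reactants: 32 the aryl acetate
Product: 33 (1S,3R,3aR,4R,8aS)-1-acetoxy-3-hydroxy-6,8a-dimethyl-7-oxo-3-(propan-2-yl)-1,2,3,3a,4,7,8,8a-octahydroazulen-4-yl 4-hydroxybenzoate (CNP0087181.1)
Conditions: NH4OAc (8 equiv), MeOH–H2O (4:1), rt
Reagents that add atoms: none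
Why: Acetate-catalysed methanolysis cleaves the much more electrophilic aryl acetate selectively in the presence of the alkyl acetate and the hindered benzoate.

**Compound list**
1 | methyl 1-hydroxycyclopropane-1-carboxylate | COC(=O)C1(O)CC1 | starting material
2 | tert-butyldimethylsilyl chloride | CC(C)(C)[Si](C)(C)Cl | starting material
3 | methyl 1-[(tert-butyldimethylsilyl)oxy]cyclopropane-1-carboxylate | COC(=O)C1(O[Si](C)(C)C(C)(C)C)CC1 | intermediate
4 | 1-[(tert-butyldimethylsilyl)oxy]cyclopropane-1-carbaldehyde | O=CC1(O[Si](C)(C)C(C)(C)C)CC1 | intermediate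
5 | 2-(triphenylphosphoranylidene)propanal | CC(C=O)=P(c1ccccc1)(c1ccccc1)c1ccccc1 | starting material
6 | (2E)-3-{1-[(tert-butyldimethylsilyl)oxy]cyclopropyl}-2-methylprop-2-enal | O=C/C(C)=C/C1(O[Si](C)(C)C(C)(C)C)CC1 | intermediate
7 | 3-methylbutan-2-one | CC(=O)C(C)C | starting material
8 | (+)-B-chlorodiisopinocampheylborane | ClB([C@H]1C[C@H]2C[C@@H]([C@@H]1C)C2(C)C)[C@H]1C[C@H]2C[C@@H]([C@@H]1C)C2(C)C | starting material
9 | 3-methylbut-1-en-2-yl diisopinocampheylborinate (enol borinate) | C=C(OB([C@H]1C[C@H]2C[C@@H]([C@@H]1C)C2(C)C)[C@H]1C[C@H]2C[C@@H]([C@@H]1C)C2(C)C)C(C)C | intermediate (not isolated)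
10 | diisopinocampheylboron aldolate of 11 | CC(C)C(=O)C[C@H](OB([C@H]1C[C@H]2C[C@@H]([C@@H]1C)C2(C)C)[C@H]1C[C@H]2C[C@@H]([C@@H]1C)C2(C)C)/C(C)=C/C1(O[Si](C)(C)C(C)(C)C)CC1 | intermediate (not isolated)
11 | (5S,6E)-7-{1-[(tert-butyldimethylsilyl)oxy]cyclopropyl}-5-hydroxy-2,6-dimethylhept-6-en-3-one | CC(C)C(=O)C[C@H](O)/C(C)=C/C1(O[Si](C)(C)C(C)(C)C)CC1 | intermediate
12 | ethynylmagnesium bromide | C#C[Mg]Br | starting material
13 | bromomagnesium alkoxide of 11 | CC(C)C(=O)C[C@H](O[Mg]Br)/C(C)=C/C1(O[Si](C)(C)C(C)(C)C)CC1 | intermediate (not isolated)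
14 | (3R,5S,6E)-7-{1-[(tert-butyldimethylsilyl)oxy]cyclopropyl}-6-methyl-3-(propan-2-yl)hept-6-en-1-yne-3,5-diol | C#C[C@](O)(C(C)C)C[C@H](O)/C(C)=C/C1(O[Si](C)(C)C(C)(C)C)CC1 | intermediate
15 | acetic anhydride | CC(=O)OC(C)=O | starting material
16 | (1E,3S,5R)-1-{1-[(tert-butyldimethylsilyl)oxy]cyclopropyl}-5-hydroxy-2-methyl-5-(propan-2-yl)hept-1-en-6-yn-3-yl acetate | C#C[C@](O)(C(C)C)C[C@H](OC(C)=O)/C(C)=C/C1(O[Si](C)(C)C(C)(C)C)CC1 | intermediate
17 | (1S,3R,8aS)-7-[(tert-butyldimethylsilyl)oxy]-3-hydroxy-8a-methyl-3-(propan-2-yl)-1,2,3,5,6,8a-hexahydroazulen-1-yl acetate | CC(=O)O[C@H]1C[C@@](O)(C(C)C)C2=CCCC(O[Si](C)(C)C(C)(C)C)=C[C@]12C | intermediate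
18 | ethylene glycol | OCCO | starting material
19 | (1S,3R,8aS)-7,7-(ethylenedioxy)-3-hydroxy-8a-methyl-3-(propan-2-yl)-1,2,3,5,6,7,8,8a-octahydroazulen-1-yl acetate | CC(=O)O[C@H]1C[C@@](O)(C(C)C)C2=CCCC3(OCCO3)C[C@]12C | intermediate
20 | borane–tetrahydrofuran | [BH3-][O+]1CCCC1 | starting material
21 | sodium perborate tetrahydrate | [Na+].[Na+].O[B-]1(O)OO[B-](O)(O)OO1 | starting material
22 | C4 alkylborane of 19 (C3 oxygen borylated) | CC(=O)O[C@H]1C[C@@](OB)(C(C)C)[C@H]2[C@H](B)CCC4(OCCO4)C[C@]12C | intermediate (not isolated)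
23 | (1S,3R,3aR,4R,8aS)-7,7-(ethylenedioxy)-3,4-dihydroxy-8a-methyl-3-(propan-2-yl)decahydroazulen-1-yl acetate | CC(=O)O[C@H]1C[C@@](O)(C(C)C)[C@H]2[C@H](O)CCC4(OCCO4)C[C@]12C | intermediate
24 | 4-acetoxybenzoyl chloride | CC(=O)Oc1ccc(cc1)C(Cl)=O | starting material
25 | (1S,3R,3aR,4R,8aS)-1-acetoxy-7,7-(ethylenedioxy)-3-hydroxy-8a-methyl-3-(propan-2-yl)decahydroazulen-4-yl 4-acetoxybenzoate | CC(=O)O[C@H]1C[C@@](O)(C(C)C)[C@H]2[C@H](OC(=O)c3ccc(OC(C)=O)cc3)CCC4(OCCO4)C[C@]12C | intermediate
26 | water | O | starting material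
27 | (1S,3R,3aR,4R,8aS)-1-acetoxy-3-hydroxy-8a-methyl-7-oxo-3-(propan-2-yl)decahydroazulen-4-yl 4-acetoxybenzoate | CC(=O)O[C@H]1C[C@@](O)(C(C)C)[C@H]2[C@H](OC(=O)c3ccc(OC(C)=O)cc3)CCC(=O)C[C@]12C | intermediate
28 | (1S,3R,3aR,4R,8aS)-1-acetoxy-3-hydroxy-8a-methyl-7-oxo-3-(propan-2-yl)-1,2,3,3a,4,7,8,8a-octahydroazulen-4-yl 4-acetoxybenzoate | CC(=O)O[C@H]1C[C@@](O)(C(C)C)[C@H]2[C@H](OC(=O)c3ccc(OC(C)=O)cc3)C=CC(=O)C[C@]12C | intermediate
29 | iodine | II | starting material
30 | (1S,3R,3aR,4S,8aS)-1-acetoxy-3-hydroxy-6-iodo-8a-methyl-7-oxo-3-(propan-2-yl)-1,2,3,3a,4,7,8,8a-octahydroazulen-4-yl 4-acetoxybenzoate | CC(=O)O[C@H]1C[C@@](O)(C(C)C)[C@H]2[C@H](OC(=O)c3ccc(OC(C)=O)cc3)C=C(I)C(=O)C[C@]12C | intermediate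
31 | tetramethylstannane | C[Sn](C)(C)C | starting material
32 | (1S,3R,3aR,4R,8aS)-1-acetoxy-3-hydroxy-6,8a-dimethyl-7-oxo-3-(propan-2-yl)-1,2,3,3a,4,7,8,8a-octahydroazulen-4-yl 4-acetoxybenzoate | CC(=O)O[C@H]1C[C@@](O)(C(C)C)[C@H]2[C@H](OC(=O)c3ccc(OC(C)=O)cc3)C=C(C)C(=O)C[C@]12C | intermediate
33 | (1S,3R,3aR,4R,8aS)-1-acetoxy-3-hydroxy-6,8a-dimethyl-7-oxo-3-(propan-2-yl)-1,2,3,3a,4,7,8,8a-octahydroazulen-4-yl 4-hydroxybenzoate | CC(=O)O[C@H]1C[C@@](O)(C(C)C)[C@H]2[C@H](OC(=O)c3ccc(O)cc3)C=C(C)C(=O)C[C@]12C | target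

**Totals**
Total step count: 15. Longest linear sequence: 15 steps (from 1).

**Steps most likely to fail**

Step 7. The fully substituted alkene terminus may slow insertion. Facial discrimination at C8a may be poor if the C1 acetoxy group and the C3 centre do not reinforce each other. Rhodium may also ionise the allylic acetate, which would trigger ring expansion of the siloxycyclopropane. The fallback removes the C1 stereocentre and the leaving group from the cyclisation and sets C1 afterwards. It sets out from 14: MnO2 in CH2Cl2 oxidises the secondary allylic alcohol to the C1-ketone enyne F1. The same [Rh(CO)2Cl]2 cycloaddition, now steered by C3 alone, should give the bicyclic C1 ketone F2. NaBH4 in EtOH at −20 °C should deliver hydride anti to the C8a methyl and the C3 isopropyl to give the 1,3-diol F3. Acetylation as in step 6 returns to the route at 17.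

Step 5. Chelation may be lost in the ethereal solvent, giving a mixture of C3 epimers, and the magnesium aldolate may undergo retro-aldol cleavage.

Step 9. The alkene lies between two quaternary carbons, so hydroboration may be sluggish; this would allow borane to reduce the acetate or would erode facial selectivity. The fallback splits the hydration into a directed oxidation and a radical reduction. It sets out from 19: VO(acac)2 (cat.) with t-BuOOH in CH2Cl2, directed by the allylic C3 hydroxyl, should give the 3a,4-epoxide F4 on the face of that hydroxyl. Trivalent titanium (Cp2TiCl from Cp2TiCl2 and Zn) with 1,4-cyclohexadiene in THF opens the epoxide homolytically to the tertiary C3a radical. The radical takes hydrogen on the face opposite the angular methyl, returning to the route at 23.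

**Further compounds**
F1 | step 7 | (1E,5R)-1-{1-[(tert-butyldimethylsilyl)oxy]cyclopropyl}-5-hydroxy-2-methyl-5-(propan-2-yl)hept-1-en-6-yn-3-one | C#C[C@](O)(C(C)C)CC(=O)/C(C)=C/C1(O[Si](C)(C)C(C)(C)C)CC1
F2 | step 7 | (3R,8aS)-7-[(tert-butyldimethylsilyl)oxy]-3-hydroxy-8a-methyl-3-(propan-2-yl)-2,3,5,6-tetrahydroazulen-1(8aH)-one | O=C1C[C@@](O)(C(C)C)C2=CCCC(O[Si](C)(C)C(C)(C)C)=C[C@]12C
F3 | step 7 | (1S,3R,8aS)-7-[(tert-butyldimethylsilyl)oxy]-8a-methyl-3-(propan-2-yl)-1,2,3,5,6,8a-hexahydroazulene-1,3-diol | O[C@H]1C[C@@](O)(C(C)C)C2=CCCC(O[Si](C)(C)C(C)(C)C)=C[C@]12C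
F4 | step 9 | 3a,4-epoxide of 19 with the epoxide oxygen cis to the C3 hydroxyl and trans to the C8a methyl | CC(=O)O[C@H]1C[C@@](O)(C(C)C)[C@@]2(O3)[C@H]3CCC4(OCCO4)C[C@]12C
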